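## Retrosynthetic overview

1. The target is cut between pyrone C3 and the CH2 attached to it. Fragment 1 is the bicyclic lactone carrying CH2–CHO on C3a; fragment 2 is racemic 6-(furan-3-yl)-4-methyl-5,6-dihydro-2H-pyran-2-one. The pyrone thus arrives one oxidation level too low and is aromatised by the coupling itself.
2. Enabling feature: in the pyrone ring (O1, C2–C6), C3 is the α-carbon of the lactone carbonyl C2 and is flanked by C4(Me). In the 5,6-dihydro ring, C2/C3/C4/C5 form a dienolate whose α-terminus is C3, and the sp3 C6–H (next to O1, bearing the furyl) is the hydrogen that moves to the side-chain carbon when the 3-alkylidene intermediate tautomerises to the 2-pyrone. C–C union, loss of the aldehyde oxygen and aromatisation are one operation, with no halide, metal or reductant.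
3. Fragment 1: the lactone carbonyl carbon C1 and the aldehyde carbon are first joined in a temporary cyclopentanone. It is made by a desymmetrising intramolecular benzoin reaction of a 2,2-disubstituted cyclohexane-1,3-dione (sets C3a and C7a, OH cis to CH2O) and cut by ozonolysis of its silyl enol ether into the acid (→ lactone) and the aldehyde.
4. Ring order: cyclohexane ring (bought) → temporary cyclopentanone → trans-fused γ-lactone; dihydropyranone made separately → pyrone (aromatised in the key step); the C5=C6 enone is introduced last.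

Key step: step 12

Locants used: bicyclic part as 2-benzofuran-1,4-dione (C1 lactone C=O, C3 OCH2, C3a, C4 ketone, C5=C6, C7, C7a–OH); pyrone O1, C2–C6. The target is (3aR,7aR), with 7a-OH and the lactone CH2 on the same face (trans-fused lactone).

The triazolium precatalyst of step 6 is taken as whichever enantiomer selects the ketone that leads to (3aR,7aR)-8.

## Route

Step 1
Reactants: 1 cyclohexane-1,3-dione
Product: 2 2-(prop-2-en-1-yl)cyclohexane-1,3-dione
Conditions: allyl bromide, KOH, Cu powder (cat.), H2O, rt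
Reagents that add atoms: allyl bromide C=CCBr
Why: C-allylation of the 1,3-dione enolate in water (Stetter-type alkylation) should give the 2-allyl dione, whose three allyl carbons become the side-chain CH2, the aldehyde carbon and the lactone carbonyl carbon.

Step 2
Reactants: 2 2-(prop-2-en-1-yl)cyclohexane-1,3-dione
Product: 3 2-(hydroxymethyl)-2-(prop-2-en-1-yl)cyclohexane-1,3-dione
Conditions: 37% aq. CH2O, NaHCO3 (cat.), THF, rt
Reagents that add atoms: formaldehyde C=O
Why: aldol hydroxymethylation of the doubly activated C2–H installs the future lactone CH2; the product keeps a mirror plane, so no stereocentre is set yet.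

Step 3
Reactants: 3 2-(hydroxymethyl)-2-(prop-2-en-1-yl)cyclohexane-1,3-dione
Product: 4 2-{[(tert-butyldimethylsilyl)oxy]methyl}-2-(prop-2-en-1-yl)cyclohexane-1,3-dione
Conditions: TBSCl, imidazole, CH2Cl2, 0 °C
Reagents that add atoms: tert-butyldimethylsilyl chloride CC(C)(C)[Si](C)(C)Cl
Why: silyl ether formation blocks retro-aldol loss of formaldehyde in the later basic steps.

Step 4
Reactants: 4 2-{[(tert-butyldimethylsilyl)oxy]methyl}-2-(prop-2-en-1-yl)cyclohexane-1,3-dione
Product: 6 2-{[(tert-butyldimethylsilyl)oxy]methyl}-2-(3-hydroxypropyl)cyclohexane-1,3-dione, via catechol boronate 5 (not isolated)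
Conditions: catecholborane, RhCl(PPh3)3 (2 mol%), THF, rt; then 30% H2O2, aq. NaHCO3, 0 °C
Reagents that add atoms: hydrogen peroxide OO
Why: rhodium-catalysed anti-Markovnikov hydroboration (Männig–Nöth conditions) reacts at the terminal alkene in preference to the ketones, and buffered oxidation gives the primary alcohol.

Step 5
Reactants: 6 2-{[(tert-butyldimethylsilyl)oxy]methyl}-2-(3-hydroxypropyl)cyclohexane-1,3-dione
Product: 7 3-(1-{[(tert-butyldimethylsilyl)oxy]methyl}-2,6-dioxocyclohexyl)propanal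
Conditions: Dess–Martin periodinane, CH2Cl2, rt
Reagents that add atoms: none
Why: Dess–Martin oxidation of the primary alcohol (free or as its hemiketal) should give the aldehyde under neutral conditions that leave the dione and silyl ether untouched.

Step 6
Reactants: 7 3-(1-{[(tert-butyldimethylsilyl)oxy]methyl}-2,6-dioxocyclohexyl)propanal
Product: 8 (3aR,7aR)-3a-{[(tert-butyldimethylsilyl)oxy]methyl}-7a-hydroxyhexahydro-1H-indene-1,4(2H)-dione
Conditions: cis-2-(pentafluorophenyl)-5a,10b-dihydro-4H,6H-indeno[2,1-b][1,2,4]triazolo[4,3-d][1,4]oxazin-2-ium tetrafluoroborate (10 mol%, the enantiomer that gives (3aR,7aR)-8), Et3N (10 mol%), CH2Cl2, rt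
Reagents that add atoms: none
Why: desymmetrising intramolecular crossed benzoin reaction under N-heterocyclic carbene catalysis, in which the chiral carbene chooses one of the two enantiotopic ketones (fixing C3a) and the three-carbon tether enforces the cis ring fusion, so the new tertiary OH at C7a is cis to CH2OSi.

Step 7
Reactants: 8 (3aR,7aR)-3a-{[(tert-butyldimethylsilyl)oxy]methyl}-7a-hydroxyhexahydro-1H-indene-1,4(2H)-dione
Product: 9 (3a'R,7a'R)-3a'-{[(tert-butyldimethylsilyl)oxy]methyl}-7a'-hydroxyhexahydrospiro[1,3-dioxolane-2,4'-inden]-1'(2'H)-one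
Conditions: ethylene glycol, PPTS (cat.), benzene, reflux (Dean–Stark)
Reagents that add atoms: ethylene glycol OCCO
Why: chemoselective ketalisation should occur at the cyclohexanone only, because the cyclopentanone is deactivated by its α-oxygen and by ring strain in the sp3 ketal (the selectivity used for Wieland–Miescher-type diketones).

Step 8
Reactants: 9 (3a'R,7a'R)-3a'-{[(tert-butyldimethylsilyl)oxy]methyl}-7a'-hydroxyhexahydrospiro[1,3-dioxolane-2,4'-inden]-1'(2'H)-one
Product: 10 (3a'R,7a'R)-1',7a'-bis[(tert-butyldimethylsilyl)oxy]-3a'-{[(tert-butyldimethylsilyl)oxy]methyl}-3',3a',5',6',7',7a'-hexahydrospiro[1,3-dioxolane-2,4'-indene]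
Conditions: TBSOTf (2.5 equiv), Et3N, CH2Cl2, −78 °C → rt
Reagents that add atoms: tert-butyldimethylsilyl triflate CC(C)(C)[Si](C)(C)OS(=O)(=O)C(F)(F)F
Why: soft enolisation and silylation give the silyl enol ether on the only enolisable side of the remaining ketone (the other α-carbon is quaternary) and protect the tertiary alcohol in the same operation.

Step 9
Reactants: 10 (3a'R,7a'R)-1',7a'-bis[(tert-butyldimethylsilyl)oxy]-3a'-{[(tert-butyldimethylsilyl)oxy]methyl}-3',3a',5',6',7',7a'-hexahydrospiro[1,3-dioxolane-2,4'-indene]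
Product: 11 tert-butyldimethylsilyl (6R,7R)-7-[(tert-butyldimethylsilyl)oxy]-6-{[(tert-butyldimethylsilyl)oxy]methyl}-6-(2-oxoethyl)-1,4-dioxaspiro[4.5]decane-7-carboxylate
Conditions: O3, CH2Cl2, −78 °C; Me2S, −78 °C → rt; used crude
Reagents that add atoms: ozone [O-][O+]=O
Why: ozonolysis of the silyl enol ether cuts the temporary ring between the former ketone carbon (now a silyl ester, the future lactone carbonyl) and its α-carbon (now the aldehyde of the two-carbon side chain), without touching either stereocentre.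

Step 10
Reactants: 11 tert-butyldimethylsilyl (6R,7R)-7-[(tert-butyldimethylsilyl)oxy]-6-{[(tert-butyldimethylsilyl)oxy]methyl}-6-(2-oxoethyl)-1,4-dioxaspiro[4.5]decane-7-carboxylate
Product: 13 (3aR,7aR)-7a-[(tert-butyldimethylsilyl)oxy]-4,4-(ethylenedioxy)-3a-(2-oxoethyl)hexahydro-2-benzofuran-1(3H)-one, via hydroxy acid 12 (not isolated)
Conditions: HF·pyridine, pyridine, THF, 0 °C → rt; then DCC, DMAP (cat.), CH2Cl2, rt
Reagents that add atoms: none
Why: HF·pyridine should cleave the silyl ester and the primary silyl ether but not the hindered tertiary one, and carbodiimide lactonisation (Steglich conditions) of the γ-hydroxy acid closes the trans-fused lactone, the ring fusion being fixed by the cis relation of OSi and CH2O set in step 6.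

Step 11
Reactants: 14 furan-3-carbaldehyde; 15 3-methylbut-2-enoic acid
Product: 17 6-(furan-3-yl)-4-methyl-5,6-dihydro-2H-pyran-2-one (racemic), via hydroxy acid 16 (not isolated)
Conditions: 15, LiN(iPr)2 (2.1 equiv), THF, −78 → 0 °C; 14, −78 °C → rt; then 3 M aq. HCl, rt
Reagents that add atoms: none
Why: vinylogous aldol addition of the acid dianion, which ends up γ-selective on warming, followed by acid lactonisation should give the δ-lactone; its stereocentre is left racemic because it is destroyed in step 12.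

Step 12
Reactants: 13 (3aR,7aR)-7a-[(tert-butyldimethylsilyl)oxy]-4,4-(ethylenedioxy)-3a-(2-oxoethyl)hexahydro-2-benzofuran-1(3H)-one; 17 6-(furan-3-yl)-4-methyl-5,6-dihydro-2H-pyran-2-one
Product: 21 (3aR,7aR)-7a-[(tert-butyldimethylsilyl)oxy]-4,4-(ethylenedioxy)-3a-{2-[6-(furan-3-yl)-4-methyl-2-oxo-2H-pyran-3-yl]ethyl}hexahydro-2-benzofuran-1(3H)-one, via aldol adduct 18 (not isolated), via mesylate 19 (not isolated), via alkylidene lactone 20 (not isolated)
Conditions: 17, LiN(iPr)2 (1.1 equiv), THF, −78 °C; 13, −78 °C; MsCl, −78 → 0 °C; KOtBu (2.5 equiv), 0 °C → rt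
Reagents that add atoms: none
Why: Proposed new method: LiN(iPr)2 removes a γ-proton of 17 to give the cyclic lithium dienolate, which adds through its α-carbon (C3) to the aldehyde of 13 in a kinetic, lithium-chelated aldol step; mesylation and E1cB loss of mesylate give the 3-alkylidene-3,6-dihydropyranone 20, and KOtBu then removes the C6–H (allylic, next to O1, furyl-substituted) and reprotonation at the exocyclic carbon gives the aromatic 2-pyrone, so the aldehyde carbon ends as CH2 without any reductant. The closest known reaction types are the α-selective aldol reactions of lithium dienolates of α,β-unsaturated δ-lactones and the base-mediated isoaromatisation of 2-alkylidenecyclohexenones to 2-alkylphenols. No ring is closed; the pyrone ring is aromatised. No new stereocentre survives, since the carbinol carbon, C3 and C6 all become sp2 or CH2, which is why racemic 17 and any diastereomer mixture of 18 converge. The step needs α- over γ-attack of the dienolate (lithium counter-ion, −78 °C, kinetic control) and aldehyde over lactone reactivity (the lactone carbonyl of 13 sits between two quaternary carbons and the ketone is masked as the dioxolane). Retro-aldol cleavage of the C3a–C7a bond is excluded because the tertiary oxygen is silylated, and the aromatic pyrone is the thermodynamic sink of all double-bond isomers.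

Step 13
Reactants: 21 (3aR,7aR)-7a-[(tert-butyldimethylsilyl)oxy]-4,4-(ethylenedioxy)-3a-{2-[6-(furan-3-yl)-4-methyl-2-oxo-2H-pyran-3-yl]ethyl}hexahydro-2-benzofuran-1(3H)-one
Product: 23 (3aR,7aR)-3a-{2-[6-(furan-3-yl)-4-methyl-2-oxo-2H-pyran-3-yl]ethyl}-7a-hydroxyhexahydro-2-benzofuran-1,4-dione, via ketal alcohol 22 (not isolated)
Conditions: HF·pyridine, THF, rt; then 2 M aq. HCl, THF, 40 °C
Reagents that add atoms: water O
Why: fluoride cleavage of the tertiary silyl ether and acid hydrolysis of the dioxolane (standard deprotections) should free the tertiary alcohol and the C4 ketone; the 3-furyl group is deactivated by the pyrone and should tolerate the dilute acid.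

Step 14
Reactants: 23 (3aR,7aR)-3a-{2-[6-(furan-3-yl)-4-methyl-2-oxo-2H-pyran-3-yl]ethyl}-7a-hydroxyhexahydro-2-benzofuran-1,4-dione
Product: 25 (3aR,7aR)-3a-{2-[6-(furan-3-yl)-4-methyl-2-oxo-2H-pyran-3-yl]ethyl}-7a-hydroxy-3,3a,7,7a-tetrahydro-2-benzofuran-1,4-dione (CNP0550188.1), via silyl enol ether 24 (not isolated)
Conditions: TMSOTf, Et3N, CH2Cl2, 0 °C; Pd(OAc)2 (1.1 equiv), MeCN, rt; 0.5 M aq. HCl work-up
Reagents that add atoms: none
Why: Saegusa–Ito oxidation: the C4 ketone can enolise only towards C5 (C3a is quaternary), the silyl enol ether gives a divalent palladium enolate and β-hydride elimination releases the C5=C6 enone and zerovalent palladium, while the transient O-silyl group on the tertiary alcohol prevents retro-aldol and falls off on work-up.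

## Compound list

1 | cyclohexane-1,3-dione | O=C1CCCC(=O)C1 | starting material
2 | 2-(prop-2-en-1-yl)cyclohexane-1,3-dione | C=CCC1C(=O)CCCC1=O | intermediate
3 | 2-(hydroxymethyl)-2-(prop-2-en-1-yl)cyclohexane-1,3-dione | C=CCC1(CO)C(=O)CCCC1=O | intermediate
4 | 2-{[(tert-butyldimethylsilyl)oxy]methyl}-2-(prop-2-en-1-yl)cyclohexane-1,3-dione | C=CCC1(CO[Si](C)(C)C(C)(C)C)C(=O)CCCC1=O | intermediate
5 | 2-[3-(1,3,2-benzodioxaborol-2-yl)propyl]-2-{[(tert-butyldimethylsilyl)oxy]methyl}cyclohexane-1,3-dione (not isolated) | O=C1CCCC(=O)C1(CO[Si](C)(C)C(C)(C)C)CCCB3Oc2ccccc2O3 | intermediate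
6 | 2-{[(tert-butyldimethylsilyl)oxy]methyl}-2-(3-hydroxypropyl)cyclohexane-1,3-dione | O=C1CCCC(=O)C1(CO[Si](C)(C)C(C)(C)C)CCCO | intermediate
7 | 3-(1-{[(tert-butyldimethylsilyl)oxy]methyl}-2,6-dioxocyclohexyl)propanal | O=CCCC1(CO[Si](C)(C)C(C)(C)C)C(=O)CCCC1=O | intermediate
8 | (3aR,7aR)-3a-{[(tert-butyldimethylsilyl)oxy]methyl}-7a-hydroxyhexahydro-1H-indene-1,4(2H)-dione (cis-fused; OH and CH2OSi on the same face) | O=C1CC[C@]2(CO[Si](C)(C)C(C)(C)C)C(=O)CCC[C@]12O | intermediate
9 | (3a'R,7a'R)-3a'-{[(tert-butyldimethylsilyl)oxy]methyl}-7a'-hydroxyhexahydrospiro[1,3-dioxolane-2,4'-inden]-1'(2'H)-one | O=C1CC[C@]2(CO[Si](C)(C)C(C)(C)C)C3(OCCO3)CCC[C@]12O | intermediate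
10 | (3a'R,7a'R)-1',7a'-bis[(tert-butyldimethylsilyl)oxy]-3a'-{[(tert-butyldimethylsilyl)oxy]methyl}-3',3a',5',6',7',7a'-hexahydrospiro[1,3-dioxolane-2,4'-indene] | CC(C)(C)[Si](C)(C)OC1=CC[C@]2(CO[Si](C)(C)C(C)(C)C)C3(OCCO3)CCC[C@]12O[Si](C)(C)C(C)(C)C | intermediate
11 | tert-butyldimethylsilyl (6R,7R)-7-[(tert-butyldimethylsilyl)oxy]-6-{[(tert-butyldimethylsilyl)oxy]methyl}-6-(2-oxoethyl)-1,4-dioxaspiro[4.5]decane-7-carboxylate | O=CC[C@]1(CO[Si](C)(C)C(C)(C)C)C2(OCCO2)CCC[C@]1(O[Si](C)(C)C(C)(C)C)C(=O)O[Si](C)(C)C(C)(C)C | intermediate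
12 | (6R,7R)-7-[(tert-butyldimethylsilyl)oxy]-6-(hydroxymethyl)-6-(2-oxoethyl)-1,4-dioxaspiro[4.5]decane-7-carboxylic acid (not isolated) | O=CC[C@]1(CO)C2(OCCO2)CCC[C@]1(O[Si](C)(C)C(C)(C)C)C(=O)O | intermediate
13 | (3aR,7aR)-7a-[(tert-butyldimethylsilyl)oxy]-4,4-(ethylenedioxy)-3a-(2-oxoethyl)hexahydro-2-benzofuran-1(3H)-one (trans-fused lactone; OSi and lactone CH2 on the same face) | O=CC[C@@]12COC(=O)[C@@]1(O[Si](C)(C)C(C)(C)C)CCCC23OCCO3 | intermediate
14 | furan-3-carbaldehyde | O=Cc1ccoc1 | starting material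
15 | 3-methylbut-2-enoic acid | CC(C)=CC(=O)O | starting material
16 | (2Z)-5-(furan-3-yl)-5-hydroxy-3-methylpent-2-enoic acid (racemic, not isolated) | OC(=O)/C=C(/C)CC(O)c1ccoc1 | intermediate
17 | 6-(furan-3-yl)-4-methyl-5,6-dihydro-2H-pyran-2-one (racemic) | CC1=CC(=O)OC(c2ccoc2)C1 | intermediate
18 | aldol adduct: 13 carrying 2-[6-(furan-3-yl)-4-methyl-2-oxo-3,6-dihydro-2H-pyran-3-yl]-2-hydroxyethyl on C3a (diastereomer mixture at the three new centres, not isolated) | CC4=CC(c5ccoc5)OC(=O)C4C(O)C[C@@]12COC(=O)[C@@]1(O[Si](C)(C)C(C)(C)C)CCCC23OCCO3 | intermediate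
19 | methanesulfonate of 18 (not isolated) | CC4=CC(c5ccoc5)OC(=O)C4C(OS(C)(=O)=O)C[C@@]12COC(=O)[C@@]1(O[Si](C)(C)C(C)(C)C)CCCC23OCCO3 | intermediate
20 | 3-alkylidene lactone: C3a side chain = 2-[6-(furan-3-yl)-4-methyl-2-oxo-2H-pyran-3(6H)-ylidene]ethyl (not isolated) | CC4=CC(c5ccoc5)OC(=O)C4=CC[C@@]12COC(=O)[C@@]1(O[Si](C)(C)C(C)(C)C)CCCC23OCCO3 | intermediate
21 | (3aR,7aR)-7a-[(tert-butyldimethylsilyl)oxy]-4,4-(ethylenedioxy)-3a-{2-[6-(furan-3-yl)-4-methyl-2-oxo-2H-pyran-3-yl]ethyl}hexahydro-2-benzofuran-1(3H)-one | Cc4cc(-c5ccoc5)oc(=O)c4CC[C@@]12COC(=O)[C@@]1(O[Si](C)(C)C(C)(C)C)CCCC23OCCO3 | intermediate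
22 | (3aR,7aR)-4,4-(ethylenedioxy)-3a-{2-[6-(furan-3-yl)-4-methyl-2-oxo-2H-pyran-3-yl]ethyl}-7a-hydroxyhexahydro-2-benzofuran-1(3H)-one (not isolated) | Cc4cc(-c5ccoc5)oc(=O)c4CC[C@@]12COC(=O)[C@@]1(O)CCCC23OCCO3 | intermediate
23 | (3aR,7aR)-3a-{2-[6-(furan-3-yl)-4-methyl-2-oxo-2H-pyran-3-yl]ethyl}-7a-hydroxyhexahydro-2-benzofuran-1,4-dione | Cc4cc(-c5ccoc5)oc(=O)c4CC[C@@]12COC(=O)[C@@]1(O)CCCC2=O | intermediate
24 | bis(trimethylsilyl) derivative of 23: C4 silyl enol ether (C4=C5) and 7a-O-silyl ether, same configuration (not isolated) | Cc4cc(-c5ccoc5)oc(=O)c4CC[C@@]12COC(=O)[C@@]1(O[Si](C)(C)C)CCC=C2O[Si](C)(C)C | intermediate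
25 | (3aR,7aR)-3a-{2-[6-(furan-3-yl)-4-methyl-2-oxo-2H-pyran-3-yl]ethyl}-7a-hydroxy-3,3a,7,7a-tetrahydro-2-benzofuran-1,4-dione | Cc1cc(-c2ccoc2)oc(=O)c1CC[C@@]12COC(=O)[C@@]1(O)CC=CC2=O | target

## Step count and risks

Total step count: 14. Longest linear sequence: 13 (steps 1–10, 12, 13, 14).

Steps most likely to fail:

1. Step 12 (proposed new method). The hindered, enolisable aldehyde may be deprotonated by the dienolate instead of being attacked, the dienolate may react at its γ-terminus, or the final base-mediated double-bond migration may stall or open the pyrone. Fallback, known chemistry, setting out from 13 and returning at 21: a three-component reductive alkylation. Methyl furan-3-carboxylate and the dianion of tert-butyl acetoacetate (NaH, n-BuLi) give tert-butyl 5-(furan-3-yl)-3,5-dioxopentanoate F1, which TFA/TFAA closes to 4-hydroxy-6-(furan-3-yl)-2H-pyran-2-one F2. Aldehyde 13, F2 and Hantzsch ester with L-proline (cat.) in CH2Cl2 give, by Knoevenagel condensation and hydride transfer at the nucleophilic C3, the 3-alkyl-4-hydroxypyrone F3. Tf2O/Et3N converts the 4-hydroxy group into the triflate F4, and Suzuki methylation (Pd(PPh3)4, trimethylboroxine, K2CO3, dioxane, 90 °C) gives 21.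

2. Step 7. Discrimination between the two ketones may be lost, the primary silyl ether may be cleaved, or acid may trigger an α-ketol rearrangement. Fallback, setting out from 8 and returning at 25: the ketones are told apart by oxidation state instead of protection. Aerobic dehydrogenation of the cyclohexanone (Pd(DMSO)2(TFA)2, O2, EtOAc, 60 °C) gives the enone F5. TBSOTf/Et3N gives the cyclopentanone silyl enol ether and tertiary silyl ether F6. Ozonolysis, selective for the electron-rich enol ether over the enone, gives the silyl ester aldehyde F7, and HF·pyridine then DCC gives the enone lactone aldehyde F8. The coupling of step 12 with 17 gives the O-silyl target F9, and HF·pyridine gives 25; steps 13 and 14 are then not needed.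

3. Step 14. Stoichiometric divalent palladium may palladate or oxidise the furan and pyrone, or conversion may be incomplete. Fallback, setting out from 23 and returning at 25: selenoxide elimination. The silyl enol ether 24 is treated with PhSeCl at −78 °C to give the α-phenylselanyl ketone F10; H2O2/pyridine at 0 °C oxidises selenium and syn-elimination gives 25.

Further compounds
F1 | step 12 | tert-butyl 5-(furan-3-yl)-3,5-dioxopentanoate | CC(C)(C)OC(=O)CC(=O)CC(=O)c1ccoc1
F2 | step 12 | 4-hydroxy-6-(furan-3-yl)-2H-pyran-2-one | O=c1cc(O)cc(-c2ccoc2)o1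
F3 | step 12 | (3aR,7aR)-7a-[(tert-butyldimethylsilyl)oxy]-4,4-(ethylenedioxy)-3a-{2-[6-(furan-3-yl)-4-hydroxy-2-oxo-2H-pyran-3-yl]ethyl}hexahydro-2-benzofuran-1(3H)-one | O=c4oc(-c5ccoc5)cc(O)c4CC[C@@]12COC(=O)[C@@]1(O[Si](C)(C)C(C)(C)C)CCCC23OCCO3
F4 | step 12 | 4-pyronyl trifluoromethanesulfonate of F3 | O=c4oc(-c5ccoc5)cc(OS(=O)(=O)C(F)(F)F)c4CC[C@@]12COC(=O)[C@@]1(O[Si](C)(C)C(C)(C)C)CCCC23OCCO3
F5 | step 7 | (3aR,7aR)-3a-{[(tert-butyldimethylsilyl)oxy]methyl}-7a-hydroxy-3,3a,7,7a-tetrahydro-1H-indene-1,4(2H)-dione (C5=C6 enone) | O=C1CC[C@]2(CO[Si](C)(C)C(C)(C)C)C(=O)C=CC[C@]12O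
F6 | step 7 | cyclopentanone silyl enol ether and 7a-silyl ether of F5 | CC(C)(C)[Si](C)(C)OC1=CC[C@]2(CO[Si](C)(C)C(C)(C)C)C(=O)C=CC[C@]12O[Si](C)(C)C(C)(C)C
F7 | step 7 | tert-butyldimethylsilyl (1R,6R)-1-[(tert-butyldimethylsilyl)oxy]-6-{[(tert-butyldimethylsilyl)oxy]methyl}-5-oxo-6-(2-oxoethyl)cyclohex-3-ene-1-carboxylate | O=CC[C@]1(CO[Si](C)(C)C(C)(C)C)C(=O)C=CC[C@]1(O[Si](C)(C)C(C)(C)C)C(=O)O[Si](C)(C)C(C)(C)C
F8 | step 7 | (3aR,7aR)-7a-[(tert-butyldimethylsilyl)oxy]-3a-(2-oxoethyl)-3,3a,7,7a-tetrahydro-2-benzofuran-1,4-dione | O=CC[C@@]12COC(=O)[C@@]1(O[Si](C)(C)C(C)(C)C)CC=CC2=O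
F9 | step 7 | 7a-O-(tert-butyldimethylsilyl) ether of 25 | Cc4cc(-c5ccoc5)oc(=O)c4CC[C@@]12COC(=O)[C@@]1(O[Si](C)(C)C(C)(C)C)CC=CC2=O
F10 | step 14 | 5-(phenylselanyl) derivative of 23 (epimer mixture at C5) | Cc4cc(-c5ccoc5)oc(=O)c4CC[C@@]12COC(=O)[C@@]1(O)CCC([Se]c3ccccc3)C2=O
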